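**Retrosynthetic overview**
1. Target ⇒ 13-monoangelate + angelic anhydride (C7 and C8 esters); monoangelate ⇒ 7,8,13-triol + angelic acid; triol ⇒ 7-hydroxy-8-keto-13-aldehyde by hydroxyl-directed reduction.
2. Key bond C7–C8: intramolecular carbene-catalysed cross-benzoin. The acyl-anion equivalent of the C8 aldehyde adds to one of two formyl groups on C6; this closes the seven-membered ring last and sets C6 and C7 together.
3. Keto-trialdehyde ⇒ bicyclo[3.1.1]heptan-6-one: the cyclobutanone carbon is homologated to CH–C(Me)(CH2OH)2 and both C=CH2 groups are ozonised.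
4. Bicyclic ketone ⇒ intramolecular vinylketene–alkene [2+2] of an acyclic trienoic acid: four- and six-membered rings form in one step (C4–C5 and C10–C11).
5. Trienoic acid ⇒ Rh-catalysed asymmetric alkenyl conjugate addition to pent-3-en-2-one (sets C3). Ring order: cyclobutane + cyclohexane together, then cycloheptane.

Assumption: atom labels follow longipinane numbering (C1 ketone, C2, C3 CHMe, cyclobutane C4–C5–C11–C10, C6 quaternary, C7/C8 oxygenated, C9 CH2; C12, C14, C15 = methyls on C3, C6, C10; C13 = CH2O on C6) and are kept for all intermediates; the target is (3R,4S,5S,6S,7S,8S,10R,11R) with three (Z)-2-methylbut-2-enoate (angelate) esters; angelic anhydride is taken as a purchased reagent.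

**Step 1**
Reactants: 1 pent-1-en-4-yne
Product: 2 2-[(1E)-2-methylpenta-1,4-dien-1-yl]-4,4,5,5-tetramethyl-1,3,2-dioxaborolane
Conditions: B2pin2, MeI, CuCl (10 mol %), Xantphos, NaOtBu, THF, rt
Reagents that add atoms: bis(pinacolato)diboron CC1(C)OB(OC1(C)C)B1OC(C)(C)C(C)(C)O1; iodomethane CI
Why: Copper-catalysed syn-methylboration of a terminal alkyne (borylcupration, then methylation of the alkenylcopper) puts boron on the terminal carbon and methyl on the internal carbon on the same side, which fixes the E trisubstituted alkene.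

**Step 2**
Reactants: 2 2-[(1E)-2-methylpenta-1,4-dien-1-yl]-4,4,5,5-tetramethyl-1,3,2-dioxaborolane; 3 (3E)-pent-3-en-2-one
Product: 4 (4R,5E)-4,6-dimethylnona-5,8-dien-2-one
Conditions: [Rh(OH)((S)-BINAP)]2 (2.5 mol %), KOH (20 mol %), dioxane/H2O 10:1, 60 °C
Reagents that add atoms: none
Why: Hayashi–Miyaura rhodium-catalysed asymmetric conjugate addition transfers the alkenyl group with retention of geometry, and (S)-BINAP (assigned by analogy with (S)-BINAP giving (R)-4-aryl-2-alkanones from unbranched (E)-3-alken-2-ones) sets the 4R centre, which is C3 of the target.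

**Step 3**
Reactants: 4 (4R,5E)-4,6-dimethylnona-5,8-dien-2-one
Product: 5 ethyl (2E,5R,6E)-3,5,7-trimethyldeca-2,6,9-trienoate
Conditions: (EtO)2P(O)CH2CO2Et, NaH, THF, 0 °C to reflux; 2E isomer separated by chromatography
Reagents that add atoms: triethyl phosphonoacetate CCOC(=O)CP(=O)(OCC)OCC
Why: Horner–Wadsworth–Emmons olefination of the methyl ketone gives mainly the 2E enoate, whose C3 methyl is cis to the carbonyl as step 5 requires; no stereocentre is touched.

**Step 4**
Reactants: 5 ethyl (2E,5R,6E)-3,5,7-trimethyldeca-2,6,9-trienoate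
Product: 6 (2E,5R,6E)-3,5,7-trimethyldeca-2,6,9-trienoic acid
Conditions: LiOH, THF/MeOH/H2O, rt; then 1 M HCl to pH 3
Reagents that add atoms: lithium hydroxide [Li+].[OH-]
Why: Saponification of the ethyl ester; the remote allylic stereocentre is not epimerisable.

**Step 5**
Reactants: 6 (2E,5R,6E)-3,5,7-trimethyldeca-2,6,9-trienoic acid
Product: 9 (1R,2R,5S,7R)-2,7-dimethyl-4-methylidene-7-(prop-2-en-1-yl)bicyclo[3.1.1]heptan-6-one, via acid chloride 7 (not isolated), via vinylketene 8 (not isolated)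
Conditions: (COCl)2, cat. DMF, CH2Cl2, 0 °C to rt, evaporate; then Et3N (3 equiv), toluene, 110 °C, slow addition, 0.01 M
Reagents that add atoms: none
Why: Snider-type intramolecular vinylketene–alkene [2+2] cycloaddition, in which Et3N removes a γ-hydrogen of the C3 methyl to give vinylketene 8, whose carbonyl carbon bonds to the less substituted alkene carbon and whose α-carbon bonds to the disubstituted one, so the four- and six-membered rings form together; addition is suprafacial on the E alkene (C15 methyl syn to the three-carbon bridge, allyl anti) and the C3 methyl steers the ketene to the face that avoids a 1,3-diaxial contact with that methyl, which fixes C4, C10 and C11.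

**Step 6**
Reactants: 9 (1R,2R,5S,7R)-2,7-dimethyl-4-methylidene-7-(prop-2-en-1-yl)bicyclo[3.1.1]heptan-6-one
Product: 10 (1S,2R,5S,6S,7R)-2,7-dimethyl-4-methylidene-7-(prop-2-en-1-yl)bicyclo[3.1.1]heptane-6-carbonitrile
Conditions: TosMIC, KOtBu, DME/EtOH, 0 to 40 °C
Reagents that add atoms: p-toluenesulfonylmethyl isocyanide Cc1ccc(cc1)S(=O)(=O)C[N+]#[C-]
Why: Van Leusen reductive cyanation, in which the TosMIC anion adds to the strained, non-enolisable cyclobutanone and the adduct collapses to the one-carbon-homologated nitrile; C5 forms as an epimer mixture (anti epimer drawn) that is corrected in step 7.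

**Step 7**
Reactants: 10 (1S,2R,5S,6S,7R)-2,7-dimethyl-4-methylidene-7-(prop-2-en-1-yl)bicyclo[3.1.1]heptane-6-carbonitrile
Product: 12 1-[(1S,2R,5S,6S,7R)-2,7-dimethyl-4-methylidene-7-(prop-2-en-1-yl)bicyclo[3.1.1]heptan-6-yl]ethan-1-one, via ketimine 11 (not isolated)
Conditions: MeLi, Et2O, 0 °C to rt; 1 M HCl, THF, 0 °C, 10 min; then K2CO3 (cat.), MeOH, rt
Reagents that add atoms: methyllithium [Li]C; water O
Why: Organolithium addition to the nitrile and hydrolysis of ketimine 11 give the methyl ketone, and base equilibration through the exocyclic enolate places the acetyl group anti to the three-carbon bridge (the syn epimer is 1,3-diaxial to the C3 methyl), which sets C5 with its hydrogen toward the six-membered ring.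

**Step 8**
Reactants: 12 1-[(1S,2R,5S,6S,7R)-2,7-dimethyl-4-methylidene-7-(prop-2-en-1-yl)bicyclo[3.1.1]heptan-6-yl]ethan-1-one
Product: 14 (2RS)-2-[(1S,2R,5S,6S,7R)-2,7-dimethyl-4-methylidene-7-(prop-2-en-1-yl)bicyclo[3.1.1]heptan-6-yl]propanal, via enol ether 13 (not isolated)
Conditions: Ph3P(CH2OMe)Cl, KN(SiMe3)2, THF, 0 °C to rt; then oxalic acid (cat.), THF/H2O, rt
Reagents that add atoms: (methoxymethyl)triphenylphosphonium chloride COC[P+](c1ccccc1)(c1ccccc1)c1ccccc1.[Cl-]; water O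
Why: Wittig (Levine) methoxymethylenation to enol ether 13 and mild acid hydrolysis give the homologated α-methyl aldehyde; the new C6 centre forms unselectively but is erased in step 9, and the dilute acid does not protonate the β-pinene-type methylidene.

**Step 9**
Reactants: 14 (2RS)-2-[(1S,2R,5S,6S,7R)-2,7-dimethyl-4-methylidene-7-(prop-2-en-1-yl)bicyclo[3.1.1]heptan-6-yl]propanal
Product: 16 2-[(1S,2R,5S,6S,7R)-2,7-dimethyl-4-methylidene-7-(prop-2-en-1-yl)bicyclo[3.1.1]heptan-6-yl]-2-methylpropane-1,3-diol, via aldol adduct 15 (not isolated)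
Conditions: 37 % aq. CH2O (excess), KOH, EtOH/H2O, 60 °C
Reagents that add atoms: formaldehyde C=O
Why: Tollens reaction, in which a crossed aldol with formaldehyde gives β-hydroxy aldehyde 15 with C6 quaternary and a crossed Cannizzaro reduction by a second formaldehyde gives the 1,3-diol; C6 now carries two identical CH2OH groups and is not a stereocentre.

**Step 10**
Reactants: 16 2-[(1S,2R,5S,6S,7R)-2,7-dimethyl-4-methylidene-7-(prop-2-en-1-yl)bicyclo[3.1.1]heptan-6-yl]-2-methylpropane-1,3-diol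
Product: 17 2-[(1S,2R,5S,6S,7R)-2,7-dimethyl-4-methylidene-7-(prop-2-en-1-yl)bicyclo[3.1.1]heptan-6-yl]-2-methylpropanedial
Conditions: Dess–Martin periodinane (2.4 equiv), CH2Cl2, rt
Reagents that add atoms: none
Why: Dess–Martin oxidation of both neopentyl primary alcohols under non-basic conditions gives the 2,2-disubstituted malondialdehyde, which cannot enolise.

**Step 11**
Reactants: 17 2-[(1S,2R,5S,6S,7R)-2,7-dimethyl-4-methylidene-7-(prop-2-en-1-yl)bicyclo[3.1.1]heptan-6-yl]-2-methylpropanedial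
Product: 19 2-[(1S,2R,5R,6S,7R)-2,7-dimethyl-4-oxo-7-(2-oxoethyl)bicyclo[3.1.1]heptan-6-yl]-2-methylpropanedial, via bis-ozonide 18 (not isolated)
Conditions: O3, CH2Cl2, −78 °C; then Me2S, −78 °C to rt; used crude at once
Reagents that add atoms: ozone [O-][O+]=O
Why: Ozonolysis with reductive work-up cleaves both terminal alkenes (the methylidene to the C1 ketone as in β-pinene to nopinone, the allyl group to the C8 aldehyde) under neutral conditions; no stereocentre is touched.

**Step 12**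
Reactants: 19 2-[(1S,2R,5R,6S,7R)-2,7-dimethyl-4-oxo-7-(2-oxoethyl)bicyclo[3.1.1]heptan-6-yl]-2-methylpropanedial
Product: 20 (3R,4S,5S,6R,7S,10R,11R)-7-hydroxy-1,8-dioxolongipinan-13-al
Conditions: (5aS,10bR)-2-(pentafluorophenyl)-5a,10b-dihydro-4H,6H-indeno[2,1-b][1,2,4]triazolo[4,3-d][1,4]oxazin-2-ium tetrafluoroborate (10 mol %), Et3N (10 mol %), toluene, 4 Å MS, rt
Reagents that add atoms: none
Why: Proposed new method: the triazolylidene adds to the least hindered aldehyde (CH2CHO, C8) to give the Breslow acyl-anion equivalent, which attacks one of the two more electrophilic, non-enolisable formyl groups on C6 held 1,3-diaxially beside it on the cyclobutane (seven-membered closure), while the chiral catalyst chooses between the two nearly enantiotopic formyl groups (the bicyclic core is almost mirror-symmetric) and the carbonyl face so that C6 and C7 are set together with the C7 hydroxyl cis to the C6 methyl; the closest known reactions are the desymmetrising intramolecular aldehyde–1,3-diketone crossed benzoin and chemoselective aldehyde–aldehyde cross-benzoins with hindered acceptors.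

**Step 13**
Reactants: 20 (3R,4S,5S,6R,7S,10R,11R)-7-hydroxy-1,8-dioxolongipinan-13-al
Product: 21 (3R,4S,5S,6S,7S,8S,10R,11R)-7,8,13-trihydroxylongipinan-1-one
Conditions: Me4NBH(OAc)3, MeCN/AcOH 1:1, −20 to 0 °C
Reagents that add atoms: none
Why: Hydroxyl-directed triacetoxyborohydride reduction (Saksena–Evans), in which the C7 hydroxyl binds boron and delivers hydride to the adjacent C8 ketone on its own face to give the trans-7,8-diol (sets C8), the β-hydroxy aldehyde is reduced likewise to the C13 CH2OH, and the undirected C1 ketone is left alone.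

**Step 14**
Reactants: 21 (3R,4S,5S,6S,7S,8S,10R,11R)-7,8,13-trihydroxylongipinan-1-one; 22 angelic acid, (2Z)-2-methylbut-2-enoic acid
Product: 24 (3R,4S,5S,6S,7S,8S,10R,11R)-7,8-dihydroxy-1-oxolongipinan-13-yl (2Z)-2-methylbut-2-enoate, via mixed anhydride 23 (not isolated)
Conditions: 22 (1.2 equiv), 2,4,6-trichlorobenzoyl chloride (1.2 equiv), Et3N, toluene, rt, 1 h; then 21, rt to 50 °C
Reagents that add atoms: none
Why: Yamaguchi-type esterification through mixed anhydride 23, run without a nucleophilic amine catalyst so that the Z geometry is kept, in which the bulky acyl donor takes the primary C13 hydroxyl ahead of the two secondary ones (any doubly acylated material converges to the target in step 15); no stereocentre is touched.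

**Step 15**
Reactants: 24 (3R,4S,5S,6S,7S,8S,10R,11R)-7,8-dihydroxy-1-oxolongipinan-13-yl (2Z)-2-methylbut-2-enoate; 25 angelic anhydride, (2Z)-2-methylbut-2-enoic anhydride
Product: 26 (3R,4S,5S,6S,7S,8S,10R,11R)-7,8,13-tris(angeloyloxy)longipinan-1-one (CNP0214984.1)
Conditions: LiN(SiMe3)2 (2.05 equiv), THF, −78 °C, 15 min; then 25 (3 equiv), −78 to 0 °C; sat. aq. NH4Cl
Reagents that add atoms: none
Why: Stereoconservative acylation of the two lithium alkoxides (C8 and the hindered neopentyl C7) by the symmetric anhydride, in which O–H deprotonation at −78 °C with no excess base outpaces enolisation of the C1 ketone, the absence of a nucleophilic catalyst keeps all three esters Z, and any acyl migration between O13 and O7 is degenerate because every oxygen ends as an angelate; no stereocentre is touched.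

**Compound list**
1 | pent-1-en-4-yne | C=CCC#C | starting material
2 | 2-[(1E)-2-methylpenta-1,4-dien-1-yl]-4,4,5,5-tetramethyl-1,3,2-dioxaborolane | C=CC/C(C)=C/B1OC(C)(C)C(C)(C)O1 | intermediate
3 | (3E)-pent-3-en-2-one | C/C=C/C(C)=O | starting material
4 | (4R,5E)-4,6-dimethylnona-5,8-dien-2-one | C=CC/C(C)=C/[C@H](C)CC(C)=O | intermediate
5 | ethyl (2E,5R,6E)-3,5,7-trimethyldeca-2,6,9-trienoate | C=CC/C(C)=C/[C@H](C)C/C(C)=C/C(=O)OCC | intermediate
6 | (2E,5R,6E)-3,5,7-trimethyldeca-2,6,9-trienoic acid | C=CC/C(C)=C/[C@H](C)C/C(C)=C/C(=O)O | intermediate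
7 | (2E,5R,6E)-3,5,7-trimethyldeca-2,6,9-trienoyl chloride | C=CC/C(C)=C/[C@H](C)C/C(C)=C/C(=O)Cl | intermediate
8 | (5R,6E)-5,7-dimethyl-3-methylidenedeca-1,6,9-trien-1-one (vinylketene) | C=CC/C(C)=C/[C@H](C)CC(=C)C=C=O | intermediate
9 | (1R,2R,5S,7R)-2,7-dimethyl-4-methylidene-7-(prop-2-en-1-yl)bicyclo[3.1.1]heptan-6-one | O=C1[C@@H]2[C@H](C)CC(=C)[C@H]1[C@]2(C)CC=C | intermediate
10 | (1S,2R,5S,6S,7R)-2,7-dimethyl-4-methylidene-7-(prop-2-en-1-yl)bicyclo[3.1.1]heptane-6-carbonitrile (anti epimer; C6 epimer also present) | N#C[C@H]1[C@@H]2[C@H](C)CC(=C)[C@H]1[C@]2(C)CC=C | intermediate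
11 | 1-[(1S,2R,5S,6S,7R)-2,7-dimethyl-4-methylidene-7-(prop-2-en-1-yl)bicyclo[3.1.1]heptan-6-yl]ethan-1-imine | CC(=N)[C@H]1[C@@H]2[C@H](C)CC(=C)[C@H]1[C@]2(C)CC=C | intermediate
12 | 1-[(1S,2R,5S,6S,7R)-2,7-dimethyl-4-methylidene-7-(prop-2-en-1-yl)bicyclo[3.1.1]heptan-6-yl]ethan-1-one | CC(=O)[C@H]1[C@@H]2[C@H](C)CC(=C)[C@H]1[C@]2(C)CC=C | intermediate
13 | (1S,2R,5S,6S,7R)-6-(1-methoxyprop-1-en-2-yl)-2,7-dimethyl-4-methylidene-7-(prop-2-en-1-yl)bicyclo[3.1.1]heptane (E/Z mixture) | COC=C(C)[C@H]1[C@@H]2[C@H](C)CC(=C)[C@H]1[C@]2(C)CC=C | intermediate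
14 | (2RS)-2-[(1S,2R,5S,6S,7R)-2,7-dimethyl-4-methylidene-7-(prop-2-en-1-yl)bicyclo[3.1.1]heptan-6-yl]propanal | O=CC(C)[C@H]1[C@@H]2[C@H](C)CC(=C)[C@H]1[C@]2(C)CC=C | intermediate
15 | (2RS)-3-hydroxy-2-methyl-2-[(1S,2R,5S,6S,7R)-2,7-dimethyl-4-methylidene-7-(prop-2-en-1-yl)bicyclo[3.1.1]heptan-6-yl]propanal | O=CC(C)(CO)[C@H]1[C@@H]2[C@H](C)CC(=C)[C@H]1[C@]2(C)CC=C | intermediate
16 | 2-[(1S,2R,5S,6S,7R)-2,7-dimethyl-4-methylidene-7-(prop-2-en-1-yl)bicyclo[3.1.1]heptan-6-yl]-2-methylpropane-1,3-diol | OCC(C)(CO)[C@H]1[C@@H]2[C@H](C)CC(=C)[C@H]1[C@]2(C)CC=C | intermediate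
17 | 2-[(1S,2R,5S,6S,7R)-2,7-dimethyl-4-methylidene-7-(prop-2-en-1-yl)bicyclo[3.1.1]heptan-6-yl]-2-methylpropanedial | O=CC(C)(C=O)[C@H]1[C@@H]2[C@H](C)CC(=C)[C@H]1[C@]2(C)CC=C | intermediate
18 | bis(1,2,4-trioxolane) of 17: spiro ozonide at C1 and ozonide of the allyl alkene, core as in 17, new ozonide centres unassigned | O=CC(C)(C=O)[C@H]1[C@@H]2[C@H](C)CC3(OCOO3)[C@H]1[C@]2(C)CC4OCOO4 | intermediate
19 | 2-[(1S,2R,5R,6S,7R)-2,7-dimethyl-4-oxo-7-(2-oxoethyl)bicyclo[3.1.1]heptan-6-yl]-2-methylpropanedial | O=CC(C)(C=O)[C@H]1[C@@H]2[C@H](C)CC(=O)[C@H]1[C@]2(C)CC=O | intermediate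
20 | (3R,4S,5S,6R,7S,10R,11R)-7-hydroxy-1,8-dioxolongipinan-13-al | O=C[C@]1(C)[C@H]2[C@@H]3[C@H](C)CC(=O)[C@H]2[C@]3(C)CC(=O)[C@H]1O | intermediate
21 | (3R,4S,5S,6S,7S,8S,10R,11R)-7,8,13-trihydroxylongipinan-1-one | OC[C@]1(C)[C@H]2[C@@H]3[C@H](C)CC(=O)[C@H]2[C@]3(C)C[C@H](O)[C@H]1O | intermediate
22 | angelic acid, (2Z)-2-methylbut-2-enoic acid | C/C=C(/C)C(=O)O | starting material
23 | (2Z)-2-methylbut-2-enoic 2,4,6-trichlorobenzoic anhydride (mixed anhydride) | C/C=C(/C)C(=O)OC(=O)c1c(Cl)cc(Cl)cc1Cl | intermediate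
24 | (3R,4S,5S,6S,7S,8S,10R,11R)-7,8-dihydroxy-1-oxolongipinan-13-yl (2Z)-2-methylbut-2-enoate | C/C=C(/C)C(=O)OC[C@]1(C)[C@H]2[C@@H]3[C@H](C)CC(=O)[C@H]2[C@]3(C)C[C@H](O)[C@H]1O | intermediate
25 | angelic anhydride, (2Z)-2-methylbut-2-enoic anhydride | C/C=C(/C)C(=O)OC(=O)/C(C)=C\C | starting material
26 | (3R,4S,5S,6S,7S,8S,10R,11R)-7,8,13-tris(angeloyloxy)longipinan-1-one | C/C=C(/C)C(=O)OC[C@]1(C)[C@H]2[C@@H]3[C@H](C)CC(=O)[C@H]2[C@]3(C)C[C@H](OC(=O)/C(C)=C\C)[C@H]1OC(=O)/C(C)=C\C | target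

**Totals**
Total step count: 15. Longest linear sequence: 15 steps (1 → 26).

**Three steps most likely to fail**

Step 12 (desymmetrising cross-benzoin). Risks: the carbene may attack a malondialdehyde formyl group and cause deformylation; retro-aldol of the product; weak selection between the two formyl groups. If the opposite formyl group is selected, the antipodal catalyst is used. Fallback: set out from diol 16 and come back at triol 21, desymmetrising by acyl transfer before the ring closure. Enantioselective monobenzoylation of 16 (BzCl, Et3N, CuCl2 with Ph-BOX, whichever antipode is found to set 2R in F5) gives (2R)-3-hydroxy-2-methyl-2-(bicycloheptyl)propyl benzoate F5, in which C6 is already fixed. Dess–Martin oxidation gives aldehyde F6. Ozonolysis (O3, then Me2S) passes through bis-ozonide F7 to keto-dialdehyde F8. An achiral triazolium salt (2-mesityl-6,7-dihydro-5H-pyrrolo[2,1-c][1,2,4]triazol-2-ium chloride, Et3N) then runs a plain two-aldehyde cross-benzoin to ketol benzoate F9. Me4NBH(OAc)3 gives diol benzoate F10, and K2CO3 in MeOH removes the benzoate to give 21.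

Step 5 (vinylketene [2+2]). Risks: ketene oligomerisation, γ-deprotonation at CH2 instead of CH3, modest facial selectivity. Fallback: set out from ester 5 and come back at ketone 9, replacing the ketene by a more electrophilic keteniminium ion. Kinetic deconjugation of 5 (LiN(iPr)2, HMPA, THF, −78 °C, AcOH quench) gives the 3-methylidene ester F1. Me3Al and pyrrolidine convert it to pyrrolidine amide F2. Tf2O and 2,4,6-collidine in refluxing 1,2-dichloroethane generate keteniminium triflate F3, which closes by intramolecular [2+2] to cyclobutaniminium triflate F4. Aqueous NaHCO3 hydrolyses F4 to 9.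

Step 15 (bis-angeloylation of the hindered secondary hydroxyls). Risks: slow acylation of the neopentyl C7 alkoxide, competing enolisation of the C1 ketone, and Z to E isomerisation to tiglate. Fallback: set out from monoangelate 24 and come back at target 26, building the two remaining Z alkenes after esterification. Acylation of both secondary hydroxyls with 2-[bis(2,2,2-trifluoroethoxy)phosphoryl]propanoic acid (DCC, DMAP, CH2Cl2) gives bis(phosphonopropanoate) F11. Still–Gennari olefination with acetaldehyde (KN(SiMe3)2, 18-crown-6, THF, −78 °C) then forms the two (Z)-2-methylbut-2-enoates in place to give 26.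

**Further compounds**
F1 | step 5 | ethyl (5R,6E)-5,7-dimethyl-3-methylidenedeca-6,9-dienoate | C=CC/C(C)=C/[C@H](C)CC(=C)CC(=O)OCC
F2 | step 5 | (5R,6E)-5,7-dimethyl-3-methylidene-1-(pyrrolidin-1-yl)deca-6,9-dien-1-one | C=CC/C(C)=C/[C@H](C)CC(=C)CC(=O)N1CCCC1
F3 | step 5 | 1-[(5R,6E)-5,7-dimethyl-3-methylidenedeca-1,6,9-trien-1-ylidene]pyrrolidin-1-ium trifluoromethanesulfonate | C=CC/C(C)=C/[C@H](C)CC(=C)C=C=[N+]1CCCC1.[O-]S(=O)(=O)C(F)(F)F
F4 | step 5 | 1-[(1R,2R,5S,7R)-2,7-dimethyl-4-methylidene-7-(prop-2-en-1-yl)bicyclo[3.1.1]heptan-6-ylidene]pyrrolidin-1-ium trifluoromethanesulfonate | C1(=[N+]3CCCC3)[C@@H]2[C@H](C)CC(=C)[C@H]1[C@]2(C)CC=C.[O-]S(=O)(=O)C(F)(F)F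
F5 | step 12 | (2R)-3-hydroxy-2-methyl-2-[(1S,2R,5S,6S,7R)-2,7-dimethyl-4-methylidene-7-(prop-2-en-1-yl)bicyclo[3.1.1]heptan-6-yl]propyl benzoate | O=C(OC[C@@](C)(CO)[C@H]1[C@@H]2[C@H](C)CC(=C)[C@H]1[C@]2(C)CC=C)c1ccccc1
F6 | step 12 | (2S)-2-methyl-3-oxo-2-[(1S,2R,5S,6S,7R)-2,7-dimethyl-4-methylidene-7-(prop-2-en-1-yl)bicyclo[3.1.1]heptan-6-yl]propyl benzoate | O=C(OC[C@@](C)(C=O)[C@H]1[C@@H]2[C@H](C)CC(=C)[C@H]1[C@]2(C)CC=C)c1ccccc1
F7 | step 12 | bis(1,2,4-trioxolane) of F6 (ozonide centres unassigned) | O=C(OC[C@@](C)(C=O)[C@H]1[C@@H]2[C@H](C)CC3(OCOO3)[C@H]1[C@]2(C)CC4OCOO4)c1ccccc1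
F8 | step 12 | (2S)-2-[(1S,2R,5R,6S,7R)-2,7-dimethyl-4-oxo-7-(2-oxoethyl)bicyclo[3.1.1]heptan-6-yl]-2-methyl-3-oxopropyl benzoate | O=C(OC[C@@](C)(C=O)[C@H]1[C@@H]2[C@H](C)CC(=O)[C@H]1[C@]2(C)CC=O)c1ccccc1
F9 | step 12 | [(3R,4S,5S,6S,7S,10R,11R)-7-hydroxy-1,8-dioxolongipinan-13-yl] benzoate | O=C(OC[C@]1(C)[C@H]2[C@@H]3[C@H](C)CC(=O)[C@H]2[C@]3(C)CC(=O)[C@H]1O)c1ccccc1
F10 | step 12 | [(3R,4S,5S,6S,7S,8S,10R,11R)-7,8-dihydroxy-1-oxolongipinan-13-yl] benzoate | O=C(OC[C@]1(C)[C@H]2[C@@H]3[C@H](C)CC(=O)[C@H]2[C@]3(C)C[C@H](O)[C@H]1O)c1ccccc1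
F11 | step 15 | (3R,4S,5S,6S,7S,8S,10R,11R)-13-(angeloyloxy)-1-oxolongipinane-7,8-diyl bis{2-[bis(2,2,2-trifluoroethoxy)phosphoryl]propanoate} (phosphonate α-centres unassigned) | C/C=C(/C)C(=O)OC[C@]1(C)[C@H]2[C@@H]3[C@H](C)CC(=O)[C@H]2[C@]3(C)C[C@H](OC(=O)C(C)P(=O)(OCC(F)(F)F)OCC(F)(F)F)[C@H]1OC(=O)C(C)P(=O)(OCC(F)(F)F)OCC(F)(F)F
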